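**Retrosynthetic overview**
- The enone Cα=Cβ bond is cut by retro-Claisen–Schmidt and the two acid-labile groups are removed. This leaves an 8-acetylchroman cis-diol acetonide and an O-protected 4-hydroxybenzaldehyde.
- Feature the plan rests on, in chroman numbering: O1–C8a–C4a–C5(OMe)–C6 of the benzene ring is a hidden 1,3-dioxygenated butadiene. The pyran ring O1/C2(Me2)/C3/C4/C4a/C8a with its cis-(3S,4S)-diol is a gem-dimethyl D-erythro glycal.
- The benzene ring is therefore cut at C6–C7 and C8–C8a, giving a 5-(1-methoxyvinyl) glycal diene and but-3-yn-2-one (Diels–Alder addition, then loss of H-8a and H-6).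
- The diene comes from a C4a-iodoglycal and a 1-methoxyvinylstannane (C4a–C5 bond). The glycal comes from a tertiary 4-alkyn-1-ol (O1–C8a bond), which comes from D-erythronolactone acetonide (lactone carbon = C4a, CH2O carbon = C2).
- Ring order: dioxolane (bought), pyran (step 6), benzene ring A (step 10). Ring B arrives with the aldehyde.

Key step: step 10

Remark: chroman numbering is used for the atoms of all intermediates. The anomeric carbon of 2, the THP acetal carbon of 19–21 and the carbinol carbon of 20 are carried as epimer mixtures and left open in the SMILES, because all three centres are lost later.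

**Step 1**
Reactants: 1 2,3-O-isopropylidene-D-erythronolactone
Product: 2 2,3-O-isopropylidene-D-erythrofuranose (lactol)
Conditions: i-Bu2AlH (1.1 equiv), CH2Cl2, −78 °C; MeOH, aq. potassium sodium tartrate
Reagents that add atoms: none
Why: Partial reduction of a γ-lactone, in which the aluminium hemiacetal does not collapse at −78 °C, so one hydride is delivered and the lactol is released on work-up; the new anomeric centre forms unselectively and is lost in step 2, and C3 and C4 are untouched.

**Step 2**
Reactants: 2 2,3-O-isopropylidene-D-erythrofuranose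
Product: 3 [(4R,5S)-5-ethynyl-2,2-dimethyl-1,3-dioxolan-4-yl]methanol
Conditions: dimethyl (1-diazo-2-oxopropyl)phosphonate, K2CO3, MeOH, 0 → 40 °C
Reagents that add atoms: dimethyl (1-diazo-2-oxopropyl)phosphonate, COP(=O)(OC)C(=[N+]=[N-])C(C)=O
Why: Seyferth–Gilbert homologation in its Ohira–Bestmann form, established on sugar lactols: the open hydroxy-aldehyde tautomer of 2 is trapped by the diazomethylphosphonate anion, and loss of dimethyl phosphate and N2 with 1,2-hydrogen shift gives the terminal alkyne (new carbon = C8a, former lactone carbon = C4a) under carbonate basicity that should leave the α-stereocentre C4 intact.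

**Step 3**
Reactants: 3 [(4R,5S)-5-ethynyl-2,2-dimethyl-1,3-dioxolan-4-yl]methanol
Product: 5 (4S,5S)-5-ethynyl-2,2-dimethyl-1,3-dioxolane-4-carboxylic acid, via dioxolane carbaldehyde 4 (not isolated)
Conditions: TEMPO (0.2 equiv), PhI(OAc)2 (2.2 equiv), MeCN/H2O (1:1), 23 °C
Reagents that add atoms: water, O
Why: Oxoammonium-mediated (TEMPO) oxidation carries the primary alcohol through aldehyde 4 and its hydrate to the acid at near-neutral pH, which spares the alkyne, the acetonide and the α-stereocentre C3.

**Step 4**
Reactants: 5 (4S,5S)-5-ethynyl-2,2-dimethyl-1,3-dioxolane-4-carboxylic acid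
Product: 6 methyl (4S,5S)-5-ethynyl-2,2-dimethyl-1,3-dioxolane-4-carboxylate
Conditions: MeI, K2CO3, DMF, 0 → 23 °C
Reagents that add atoms: iodomethane, CI
Why: SN2 alkylation of the potassium carboxylate by iodomethane; the terminal alkyne is far too weakly acidic to be methylated and no stereocentre is involved.

**Step 5**
Reactants: 6 methyl (4S,5S)-5-ethynyl-2,2-dimethyl-1,3-dioxolane-4-carboxylate
Product: 8 2-[(4S,5S)-5-ethynyl-2,2-dimethyl-1,3-dioxolan-4-yl]propan-2-ol, via methyl ketone 7 (not isolated)
Conditions: MeMgBr (3.5 equiv), THF, −20 → 23 °C; aq. NH4Cl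
Reagents that add atoms: methylmagnesium bromide, C[Mg]Br
Why: Double Grignard addition to the ester through ketone 7 installs the gem-dimethyl carbinol (C2 and O1); one further equivalent is consumed by the acetylenic C–H, which is restored on quench, and addition at low temperature is faster than enolisation, so C3 is retained.

**Step 6**
Reactants: 8 2-[(4S,5S)-5-ethynyl-2,2-dimethyl-1,3-dioxolan-4-yl]propan-2-ol
Product: 9 (3S,4S)-2,2-dimethyl-3,4-dihydro-2H-pyran-3,4-diol 3,4-acetonide (cis-fused glycal)
Conditions: W(CO)6 (0.25 equiv), DABCO (2 equiv), THF, hν (350 nm), 60 °C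
Reagents that add atoms: none
Why: Tungsten-vinylidene alkynol cycloisomerisation, the known endo route from 4-alkyn-1-ols to glycals: photogenerated W(CO)5 isomerises the terminal alkyne to a vinylidene whose electrophilic carbon (C8a) is attacked by the hydroxyl (O1) in a 6-endo sense, amine-assisted protodemetalation gives the enol ether, and the cis-dioxolane together with the gem-dimethyl group holds the two reacting ends close.

**Step 7**
Reactants: 9 (3S,4S)-2,2-dimethyl-3,4-dihydro-2H-pyran-3,4-diol 3,4-acetonide
Product: 10 (3S,4R)-5-iodo-2,2-dimethyl-3,4-dihydro-2H-pyran-3,4-diol 3,4-acetonide (same spatial arrangement; the C4 descriptor changes by priority only)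
Conditions: NIS (1.2 equiv), AgNO3 (0.2 equiv), MeCN, 75 °C, dark
Reagents that add atoms: N-iodosuccinimide, O=C1CCC(=O)N1I
Why: Electrophilic iodination–elimination of an enol ether, known as a one-step conversion of glycals into 2-iodoglycals: silver-activated NIS delivers I+ to the nucleophilic β-carbon C4a, and loss of the C4a proton from the oxocarbenium stage restores the C4a=C8a double bond while succinimide takes up the acid, so the allylic acetonide should not ionise.

**Step 8**
Reactants: 11 methyl vinyl ether
Product: 13 tributyl(1-methoxyvinyl)stannane, via 1-methoxyvinyllithium 12 (not isolated)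
Conditions: t-BuLi, THF/pentane, −78 → 0 °C; Bu3SnCl, −78 → 23 °C
Reagents that add atoms: tributyltin chloride, CCCC[Sn](Cl)(CCCC)CCCC
Why: Oxygen-directed kinetic α-lithiation of the vinyl ether by t-BuLi and trapping of 12 with Bu3SnCl is the standard preparation of distillable 1-alkoxyvinylstannanes.

**Step 9**
Reactants: 10 (3S,4R)-5-iodo-2,2-dimethyl-3,4-dihydro-2H-pyran-3,4-diol 3,4-acetonide; 13 tributyl(1-methoxyvinyl)stannane
Product: 14 (3S,4S)-5-(1-methoxyvinyl)-2,2-dimethyl-3,4-dihydro-2H-pyran-3,4-diol 3,4-acetonide (diene)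
Conditions: Pd(PPh3)4 (5 mol %), CuI (10 mol %), CsF (2 equiv), DMF, 45 °C; filtration through Et3N-deactivated silica
Reagents that add atoms: none
Why: Stille coupling forms C4a–C5: zerovalent palladium inserts into the vinylic C–I bond, CuI and fluoride speed up transfer of the 1-methoxyvinyl group and remove tin as insoluble Bu3SnF, and the non-acidic medium and deactivated silica keep both enol ethers of the 2-alkoxydiene intact.

**Step 10**
Reactants: 14 (3S,4S)-5-(1-methoxyvinyl)-2,2-dimethyl-3,4-dihydro-2H-pyran-3,4-diol 3,4-acetonide; 15 but-3-yn-2-one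
Product: 17 (3S,4S)-8-acetyl-5-methoxy-2,2-dimethylchroman-3,4-diol 3,4-acetonide, via cyclohexadiene cycloadduct 16 (not isolated)
Conditions: 15 (1.5 equiv), 2,6-di-tert-butylpyridine (0.1 equiv), PhMe (1 M), 23 → 45 °C; then DDQ (1.05 equiv), −20 → 0 °C, same flask
Reagents that add atoms: none
Why: The diene C8a=C4a–C5=C6, raised in energy by O1 on C8a and by the methoxy group on C5, should add ynone 15 in a normal-demand, concerted but highly asynchronous [4π+2π] cycloaddition in which the unsubstituted terminus C6 bonds first to the β-carbon of the ynone (future C7) and C8a then closes onto the acyl-bearing carbon (future C8). The closest known reaction types are the Diels–Alder/dehydrogenation sequence that turns 2-vinyl glycals into chromans and the cycloaddition of 1,3-dioxygenated (Danishefsky-type) dienes to ynones. The one ring closed is the six-membered carbocycle C4a–C5–C6–C7–C8–C8a, formed by intermolecular [4+2] annulation across the C4a–C8a edge of the pyran, first as 1,4-cyclohexadiene 16 with sp3 carbons C6 and C8a. DDQ, added cold only after 14 is consumed because it would attack the free diene, should take H-8a as hydride (doubly allylic, α to O1, vinylogously stabilised by the methoxy group), and the resulting arenium ion loses a proton from C6 to give the benzene ring. The only new stereocentre is C8a of 16, set by approach of 15 to the diene face opposite the acetonide and erased on aromatisation, while C3 and C4 are not involved. The step needs regioselectivity, which the matched push of both oxygen donors towards C6 secures, and chemoselectivity for dehydrogenation over 1,4-elimination of O1 with H-6, which is served by the neutral medium guarded by a hindered pyridine, the low oxidation temperature, the precipitation of the hydroquinone from toluene and the high hydride-donor ability of H-8a.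

**Step 11**
Reactants: 18 4-hydroxybenzaldehyde
Product: 19 4-(tetrahydro-2H-pyran-2-yloxy)benzaldehyde (racemic)
Conditions: 3,4-dihydro-2H-pyran, PPTS (cat.), CH2Cl2, 23 °C
Reagents that add atoms: 3,4-dihydro-2H-pyran, C1=COCCC1
Why: Acid-catalysed addition of the phenol to the enol ether of dihydropyran gives a base-stable acetal; its new acetal centre is racemic and disappears in step 13.

**Step 12**
Reactants: 17 (3S,4S)-8-acetyl-5-methoxy-2,2-dimethylchroman-3,4-diol 3,4-acetonide; 19 4-(tetrahydro-2H-pyran-2-yloxy)benzaldehyde
Product: 21 (3S,4S)-5-methoxy-2,2-dimethyl-8-[(E)-3-(4-(tetrahydro-2H-pyran-2-yloxy)phenyl)acryloyl]chroman-3,4-diol 3,4-acetonide, via aldol adduct 20 (not isolated)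
Conditions: KOH, EtOH, 23 °C
Reagents that add atoms: none
Why: Claisen–Schmidt condensation: the only enolisable partner is methyl ketone 17, aldol 20 dehydrates by E1cB under the same conditions to the conjugated enone whose E geometry is the thermodynamic outcome, and acetonide, THP acetal and aryl ethers are stable to hydroxide (no free ortho-phenol, hence no flavanone closure).

**Step 13**
Reactants: 21 (3S,4S)-5-methoxy-2,2-dimethyl-8-[(E)-3-(4-(tetrahydro-2H-pyran-2-yloxy)phenyl)acryloyl]chroman-3,4-diol 3,4-acetonide
Product: 23 (E)-1-[(3S,4S)-3,4-dihydroxy-5-methoxy-2,2-dimethylchroman-8-yl]-3-(4-hydroxyphenyl)prop-2-en-1-one (CNP0078858.1), via phenol acetonide 22 (not isolated)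
Conditions: AcOH/THF/H2O (4:1:1), 45 °C
Reagents that add atoms: none
Why: Hydrolysis of the THP acetal and then of the isopropylidene ketal proceeds through oxocarbenium ions centred on the protecting-group carbons, so the C3–O and C4–O bonds are never broken and the cis-(3S,4S) configuration is kept; a weak carboxylic acid in water (no alcohol solvent) is chosen so that the benzylic C4–OH, flanked by two ortho oxygen donors, is neither ionised nor etherified.

**Compound list**
1 | 2,3-O-isopropylidene-D-erythronolactone, (3aR,6aR) | O=C1OC[C@H]2OC(C)(C)O[C@@H]12 | starting material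
2 | 2,3-O-isopropylidene-D-erythrofuranose (anomer mixture) | OC1OC[C@H]2OC(C)(C)O[C@@H]12 | intermediate
3 | [(4R,5S)-5-ethynyl-2,2-dimethyl-1,3-dioxolan-4-yl]methanol | C#C[C@@H]1OC(C)(C)O[C@@H]1CO | intermediate
4 | (4S,5S)-5-ethynyl-2,2-dimethyl-1,3-dioxolane-4-carbaldehyde | C#C[C@@H]1OC(C)(C)O[C@@H]1C=O | intermediate
5 | (4S,5S)-5-ethynyl-2,2-dimethyl-1,3-dioxolane-4-carboxylic acid | C#C[C@@H]1OC(C)(C)O[C@@H]1C(=O)O | intermediate
6 | methyl (4S,5S)-5-ethynyl-2,2-dimethyl-1,3-dioxolane-4-carboxylate | C#C[C@@H]1OC(C)(C)O[C@@H]1C(=O)OC | intermediate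
7 | 1-[(4S,5S)-5-ethynyl-2,2-dimethyl-1,3-dioxolan-4-yl]ethanone | C#C[C@@H]1OC(C)(C)O[C@@H]1C(C)=O | intermediate
8 | 2-[(4S,5S)-5-ethynyl-2,2-dimethyl-1,3-dioxolan-4-yl]propan-2-ol | C#C[C@@H]1OC(C)(C)O[C@@H]1C(C)(C)O | intermediate
9 | (3S,4S)-2,2-dimethyl-3,4-dihydro-2H-pyran-3,4-diol 3,4-acetonide | C1=COC(C)(C)[C@H]2OC(C)(C)O[C@@H]12 | intermediate
10 | (3S,4R)-5-iodo-2,2-dimethyl-3,4-dihydro-2H-pyran-3,4-diol 3,4-acetonide | IC1=COC(C)(C)[C@H]2OC(C)(C)O[C@@H]12 | intermediate
11 | methyl vinyl ether | C=COC | starting material
12 | 1-methoxyvinyllithium | [Li]C(=C)OC | intermediate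
13 | tributyl(1-methoxyvinyl)stannane | C=C(OC)[Sn](CCCC)(CCCC)CCCC | intermediate
14 | (3S,4S)-5-(1-methoxyvinyl)-2,2-dimethyl-3,4-dihydro-2H-pyran-3,4-diol 3,4-acetonide | C=C(OC)C1=COC(C)(C)[C@H]2OC(C)(C)O[C@@H]12 | intermediate
15 | but-3-yn-2-one | CC(=O)C#C | starting material
16 | (3S,4S,8aR)-8-acetyl-5-methoxy-2,2-dimethyl-3,4,6,8a-tetrahydro-2H-chromene-3,4-diol 3,4-acetonide (H-8a on the acetonide face) | COC1=C2[C@@H]3OC(C)(C)O[C@@H]3C(C)(C)O[C@H]2C(C(C)=O)=CC1 | intermediate
17 | (3S,4S)-8-acetyl-5-methoxy-2,2-dimethylchroman-3,4-diol 3,4-acetonide | COc1ccc(C(C)=O)c2c1[C@@H]3OC(C)(C)O[C@@H]3C(C)(C)O2 | intermediate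
18 | 4-hydroxybenzaldehyde | O=Cc1ccc(O)cc1 | starting material
19 | 4-(tetrahydro-2H-pyran-2-yloxy)benzaldehyde (racemic) | O=Cc1ccc(OC2CCCCO2)cc1 | intermediate
20 | β-hydroxy ketone from 17 and 19 (carbinol and THP epimers) | COc1ccc(C(=O)CC(O)c2ccc(OC3CCCCO3)cc2)c2c1[C@@H]3OC(C)(C)O[C@@H]3C(C)(C)O2 | intermediate
21 | (E)-chalcone, THP ether and 3,4-acetonide, (3S,4S) | COc1ccc(C(=O)/C=C/c2ccc(OC3CCCCO3)cc2)c2c1[C@@H]3OC(C)(C)O[C@@H]3C(C)(C)O2 | intermediate
22 | (E)-chalcone, free phenol and 3,4-acetonide, (3S,4S) | COc1ccc(C(=O)/C=C/c2ccc(O)cc2)c2c1[C@@H]3OC(C)(C)O[C@@H]3C(C)(C)O2 | intermediate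
23 | (E)-1-[(3S,4S)-3,4-dihydroxy-5-methoxy-2,2-dimethylchroman-8-yl]-3-(4-hydroxyphenyl)prop-2-en-1-one | COc1ccc(C(=O)/C=C/c2ccc(O)cc2)c2c1[C@H](O)[C@H](O)C(C)(C)O2 | target

**Step count**
- Total: 13 steps.
- Longest linear sequence: 11 steps (steps 1–7, 9, 10, 12, 13).

**Steps most likely to fail**

1. Step 10.
   - Process at risk: after the cycloaddition, departure of O1 from C8a together with a C6 proton (ring-opening aromatisation) may be faster than hydride transfer to the quinone. The doubly activated diene may also hydrolyse or oligomerise before it adds.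
   - Fallback, setting out from 14 and returning at 17: 14 is heated with methyl vinyl ketone (PhMe, 60 °C) in place of the ynone. The same donor polarisation should give the endo cyclohexene adduct F1, which cannot become aromatic by a single elimination and can be handled.
   - DDQ (2.3 equiv, PhMe, 23 → 80 °C) should first remove H-8a as hydride and the acidic H-8 as proton, giving the 6,7-dihydro dienyl ketone F2. In F2, O1 sits on an sp2 carbon and can no longer leave. The second dehydrogenation across C6–C7 then gives 17.

2. Step 6.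
   - Process at risk: slow addition of the hindered tertiary hydroxyl to the tungsten vinylidene, so that the catalyst decays. Competing 5-exo closure onto C4a is also possible.
   - Fallback, setting out from 8 and returning at 9: anti-Markovnikov hydration of the alkyne by hydroboration with dicyclohexylborane (excess to cover the OH, THF, 0 °C) and oxidation with NaBO3·4H2O should give the 2-deoxy lactol F3.
   - MsCl/Et3N (CH2Cl2, −40 °C → reflux) converts F3 through the anomeric mesylate F4 into glycal 9 by loss of a C4a proton. This is the known lactol-to-glycal dehydration.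

3. Step 9.
   - Process at risk: sluggish insertion and transmetalation at the hindered, electron-rich iodide, protodestannylation of 13, or hydrolysis of the methoxyvinyl group during isolation.
   - Fallback, setting out from 10 and returning at 14: methoxycarbonylation of the iodide (PdCl2(PPh3)2, CO 1 atm, MeOH, Et3N, DMF, 60 °C) should give the robust, chromatographable methyl ester F5.
   - Carbonyl methylenation of F5 with the Tebbe reagent Cp2Ti(μ-CH2)(μ-Cl)AlMe2 (pyridine, THF/PhMe, −40 → 23 °C, basic quench) converts CO2Me directly into C(OMe)=CH2. This gives 14 tin-free under basic conditions.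

**Further compounds**
F1 | step 10 | endo Diels–Alder adduct of 14 with methyl vinyl ketone (8-acetyl-5-methoxy-3,4,6,7,8,8a-hexahydro-2H-chromene acetonide, acetyl cis to O1) | COC1=C2[C@@H]3OC(C)(C)O[C@@H]3C(C)(C)O[C@H]2[C@@H](C(C)=O)CC1
F2 | step 10 | (3S,4S)-8-acetyl-5-methoxy-2,2-dimethyl-3,4,6,7-tetrahydro-2H-chromene-3,4-diol 3,4-acetonide | COC1=C2[C@@H]3OC(C)(C)O[C@@H]3C(C)(C)OC2=C(C(C)=O)CC1
F3 | step 6 | 2-deoxy lactol: 6,6-dimethyltetrahydro-2H-pyran-2,4,5-triol 4,5-acetonide (anomer mixture) | OC1C[C@@H]2OC(C)(C)O[C@@H]2C(C)(C)O1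
F4 | step 6 | anomeric mesylate of F3 | CS(=O)(=O)OC1C[C@@H]2OC(C)(C)O[C@@H]2C(C)(C)O1
F5 | step 9 | methyl (3S,4S)-3,4-dihydroxy-2,2-dimethyl-3,4-dihydro-2H-pyran-5-carboxylate 3,4-acetonide | COC(=O)C1=COC(C)(C)[C@H]2OC(C)(C)O[C@@H]12
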